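## Retrosynthetic overview
- **Ring C is closed last.** The C7–O bond of the (6E)-alkylidene butenolide is formed on the finished 6/10 carbocycle by dehydrogenative 5-exo lactonisation of a macrocyclic (2Z,4E)-dienoic acid. This is the key step and it is new.
- **Ring B** is closed at C8–C9 by an intramolecular B-alkyl Suzuki coupling between a C10 exocyclic methylene and an (E)-enol tosylate. The hydroboration sets C10.
- **C6=C7–C8/C17–C19** come from cross metathesis of the vinyl carbinol with a vinyl β-keto ester. **C14–OAc** comes from ozonolysis and Criegee rearrangement of the isopropenyl group (C–O formed with retention).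
- **C1–C2** comes from C-acylation of (S)-carvone with the lactone made from (S)-linalool, which brings in C5. Methylation then sets C1 and a chelate-controlled reduction sets C2.
- **Ring order:** A (from carvone), then B, then C.

Atom labels follow briarane numbering: C1 quaternary, C2 isovalerate carbinol, C5 tertiary carbinol, C6=C7, C8=C17, C9 methylene, C10 ring-fusion CH, C11=C12, C14 acetate carbinol, C19 lactone carbonyl.

Assumption: (S)-(+)-linalool (coriandrol) is bought at about 90% ee. Its minor enantiomer becomes a diastereomer after coupling with enantiopure carvone and is removed by chromatography.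

## Route

Step 1
Reactants: 1 (S)-(+)-linalool
Product: 3 (5S)-5-ethenyl-5-methyloxolan-2-one, via lactol 2 (not isolated)
Conditions: O3 (1.0 equiv, Sudan Red 7B end point), CH2Cl2, −78 °C; Me2S; then TEMPO (10 mol %), PhI(OAc)2, CH2Cl2, rt
Reagents that add atoms: ozone, [O-][O+]=O
Why: Chemoselective ozonolysis cleaves the electron-rich trisubstituted olefin far faster than the vinyl group, the hydroxy aldehyde closes to lactol 2, and TEMPO/PhI(OAc)2 oxidation gives the lactone with the linalool stereocentre (future C5) untouched.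

Step 2
Reactants: 4 (S)-(+)-carvone; 3 (5S)-5-ethenyl-5-methyloxolan-2-one
Product: 6 (5S)-6-[(4S)-4-hydroxy-4-methylhex-5-enoyl]-2-methyl-5-(prop-1-en-2-yl)cyclohex-2-en-1-one (C1 epimers, enol and hemiketal forms), via lithium dienolate 5 (not isolated)
Conditions: 4 (2.2 equiv), LiN(iPr)2 (2.2 equiv), THF, −78 °C; 3 (1.0 equiv), −78 → −20 °C; AcOH
Reagents that add atoms: none
Why: Crossed Claisen C-acylation of the kinetic α′-enolate of carvone by the unhindered lactone carbonyl is driven forward because the second equivalent of enolate deprotonates the β-diketone, and C1 remains epimerisable at this stage.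

Step 3
Reactants: 6 β-diketone
Product: 7 (5R,6R)-6-[(4S)-4-hydroxy-4-methylhex-5-enoyl]-2,6-dimethyl-5-(prop-1-en-2-yl)cyclohex-2-en-1-one
Conditions: MeI, K2CO3, acetone, rt
Reagents that add atoms: iodomethane, CI
Why: In this C-alkylation of a β-diketone enolate, MeI enters anti to the neighbouring isopropenyl group and so sets the quaternary C1 with the methyl trans to isopropenyl.

Step 4
Reactants: 7 methylated diketone
Product: 8 (5R,6R)-6-[(1S,4S)-1,4-dihydroxy-4-methylhex-5-en-1-yl]-2,6-dimethyl-5-(prop-1-en-2-yl)cyclohex-2-en-1-one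
Conditions: Zn(BH4)2, Et2O, −78 → −30 °C; H2O
Reagents that add atoms: none
Why: In this chelation-controlled 1,3-dicarbonyl reduction zinc bridges the C2 and C10 oxygens, the saturated side-chain ketone reacts before the hindered conjugated one, and hydride arrives from the chelate face carrying the small C1 methyl (anti to the C14 ring branch) to give (2S).

Step 5
Reactants: 8 keto diol
Product: 9 (1S,4S)-1-[(1R,6R)-1,3-dimethyl-2-oxo-6-(prop-1-en-2-yl)cyclohex-3-en-1-yl]-4-hydroxy-4-methylhex-5-en-1-yl 3-methylbutanoate
Conditions: isovaleric anhydride, Et3N, DMAP (cat.), CH2Cl2, rt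
Reagents that add atoms: isovaleric anhydride, CC(C)CC(=O)OC(=O)CC(C)C
Why: DMAP-catalysed acylation esterifies the secondary C2 alcohol and leaves the tertiary C5 alcohol free, and it also removes any retro-aldol risk in later steps.

Step 6
Reactants: 10 2-(trimethylsilyl)ethanol; 11 propanoyl chloride
Product: 12 2-(trimethylsilyl)ethyl propanoate
Conditions: Et3N, CH2Cl2, 0 °C
Reagents that add atoms: none
Why: Simple acyl chloride esterification installs a fluoride-labile ester that can be removed later without touching the acetate or the isovalerate.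

Step 7
Reactants: 12 2-(trimethylsilyl)ethyl propanoate; 13 acrolein
Product: 15 2-(trimethylsilyl)ethyl 3-hydroxy-2-methylpent-4-enoate (diastereomer mixture), via lithium ester enolate 14 (not isolated)
Conditions: LiN(iPr)2, THF, −78 °C; 13; AcOH
Reagents that add atoms: none
Why: The lithium ester enolate adds 1,2 to acrolein in an aldol addition, and both new stereocentres are erased in later steps.

Step 8
Reactants: 15 allylic β-hydroxy ester
Product: 16 2-(trimethylsilyl)ethyl 2-methyl-3-oxopent-4-enoate
Conditions: Dess–Martin periodinane, NaHCO3, CH2Cl2, 0 °C (used at once)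
Reagents that add atoms: none
Why: Dess–Martin oxidation gives the vinyl β-keto ester under neutral conditions that avoid its polymerisation.

Step 9
Reactants: 9 isovalerate; 16 vinyl β-keto ester
Product: 17 2-(trimethylsilyl)ethyl (4E,6S,9S)-9-[(1R,6R)-1,3-dimethyl-2-oxo-6-(prop-1-en-2-yl)cyclohex-3-en-1-yl]-6-hydroxy-2,6-dimethyl-9-(3-methylbutanoyloxy)-3-oxonon-4-enoate (C17 epimers)
Conditions: second-generation Hoveyda–Grubbs catalyst (5 mol %), 16 (3 equiv), CH2Cl2, 40 °C
Reagents that add atoms: none
Why: Olefin cross metathesis of the free tertiary allylic alcohol with the vinyl ketone in excess is E-selective, and the isopropenyl and enone olefins are spectators.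

Step 10
Reactants: 17 enone β-keto ester
Product: 18 2-(trimethylsilyl)ethyl (2E,4E,6S,9S)-9-[(1R,6R)-1,3-dimethyl-2-oxo-6-(prop-1-en-2-yl)cyclohex-3-en-1-yl]-6-hydroxy-2,6-dimethyl-9-(3-methylbutanoyloxy)-3-(4-methylbenzenesulfonyloxy)nona-2,4-dienoate
Conditions: TsCl, N-methylimidazole, Et3N, CH2Cl2, −15 → 0 °C
Reagents that add atoms: 4-toluenesulfonyl chloride, Cc1ccc(cc1)S(=O)(=O)Cl
Why: In this stereocomplementary enol tosylation of an α-substituted β-keto ester the non-chelated ammonium enolate is trapped as the E enol tosylate (OTs trans to the ester, so C7 is cis to C19), and the tertiary alcohol is inert.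

Step 11
Reactants: 18 dienyl tosylate
Product: 21 2-(trimethylsilyl)ethyl (2E,4E,6S,9S)-9-[(1S,6S)-6-acetoxy-1,3-dimethyl-2-oxocyclohex-3-en-1-yl]-6-hydroxy-2,6-dimethyl-9-(3-methylbutanoyloxy)-3-(4-methylbenzenesulfonyloxy)nona-2,4-dienoate, via methoxy hydroperoxide 19 (not isolated), via peroxyacetate 20 (not isolated)
Conditions: O3, CH2Cl2/MeOH 5:1, NaHCO3, −78 °C (Sudan Red 7B end point); concentrate; Ac2O (1.3 equiv), Et3N, DMAP (cat.), CH2Cl2, 0 → 40 °C
Reagents that add atoms: ozone, [O-][O+]=O; methanol, CO
Why: Ozone attacks the only electron-rich olefin, methanol traps the carbonyl oxide, and O-acetylation triggers the Criegee rearrangement in which C14 migrates to oxygen with retention, so the carvone stereocentre becomes the (14S)-acetate built from the isopropenyl carbons.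

Step 12
Reactants: 21 acetoxy enone
Product: 22 2-(trimethylsilyl)ethyl (2E,4E,6S,9S)-9-[(1S,6S)-6-acetoxy-1,3-dimethyl-2-methylidenecyclohex-3-en-1-yl]-6-hydroxy-2,6-dimethyl-9-(3-methylbutanoyloxy)-3-(4-methylbenzenesulfonyloxy)nona-2,4-dienoate
Conditions: Zn, CH2Br2, TiCl4 (pre-aged reagent, excess), THF/CH2Cl2, 0 °C → rt
Reagents that add atoms: dibromomethane, BrCBr
Why: Takai–Oshima–Lombardo methylenation is non-basic and attacks ketones but not esters or sulfonates, so the hindered C10 ketone becomes the exocyclic methylene whose carbon is C9.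

Step 13
Reactants: 22 exocyclic diene tosylate
Product: 24 6/10-bicyclic 2-(trimethylsilyl)ethyl (6E,8(17)Z)-dienoate (1S,2S,5S,10S,14S; ring C still open between O and C7), via bis-boryl adduct 23 (not isolated)
Conditions: 9-BBN (2.3 equiv), THF, 0 °C → rt; then syringe-pump addition to Pd(OAc)2 (10 mol %), SPhos (20 mol %), K3PO4, THF/H2O, 60 °C (final 1 mM)
Reagents that add atoms: none
Why: 9-BBN hydroborates only the terminal methylene, from the face opposite the pseudoaxial C1 methyl (side chain pseudoequatorial), which places H-10 trans to that methyl (10S), and the intramolecular B-alkyl Suzuki–Miyaura coupling then joins C9 to C8 with retention of the enol tosylate geometry to close ring B.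

Step 14
Reactants: 24 macrocyclic silylethyl ester
Product: 25 6/10-bicyclic (6E,8(17)Z)-dienoic acid (1S,2S,5S,10S,14S)
Conditions: Bu4NF, AcOH (1:1, 1.5 equiv), THF, 0 °C → rt
Reagents that add atoms: none
Why: Fluoride-induced β-fragmentation of the 2-(trimethylsilyl)ethyl ester frees the acid under buffered conditions that leave the acetate, the isovalerate and the tertiary allylic alcohol intact.

Step 15
Reactants: 25 macrocyclic dienoic acid
Product: 27 CNP0208239.1, via iodolactone 26 (not isolated)
Conditions: Bu4NI (10 mol %), tBuOOH (decane solution, 1.5 equiv), K2CO3 (20 mol %), EtOAc, 25 °C, dark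
Reagents that add atoms: none
Why: Proposed new method: tBuOOH oxidises Bu4NI to ammonium hypoiodite, which converts the acid into an acyl hypoiodite that delivers iodonium to the adjacent C6=C7 bond and closes the C7–O bond by anti 5-exo iodolactonisation (6-endo attack at neopentyl C6 would give a strained bridged pyranone), after which anti E2/E1cB loss of HI at the acidic γ-H returns iodide to the cycle, and because anti addition followed by anti elimination inverts the olefin skeleton the E ring olefin becomes the required (6E)-alkylidene with C5 cis to C8 while C5 is untouched; the closest known reaction types are stoichiometric iodolactonisation–dehydroiodination and hypoiodite-catalysed oxidative C–O cyclisation of carbonyl compounds, neither of which has been shown for dehydrogenative lactonisation of a 2,4-dienoic acid.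

## Compound list
1 | (S)-(+)-linalool | C=C[C@@](C)(O)CCC=C(C)C | starting material
2 | (5S)-5-ethenyl-5-methyloxolan-2-ol (anomers) | C=C[C@]1(C)CCC(O)O1 | intermediate
3 | (5S)-5-ethenyl-5-methyloxolan-2-one | C=C[C@]1(C)CCC(=O)O1 | intermediate
4 | (S)-(+)-carvone | CC1=CC[C@@H](CC1=O)C(C)=C | starting material
5 | lithium cross-conjugated dienolate of (S)-carvone | CC1=CC[C@H](C(C)=C)C=C1[O-].[Li+] | intermediate
6 | β-diketone, C1 epimerisable (5S; side chain 4S) | C=C[C@@](C)(O)CCC(=O)C1C(=O)C(C)=CC[C@@H]1C(C)=C | intermediate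
7 | C1-methylated diketone (briarane 1R,5S,14R) | C=C[C@@](C)(O)CCC(=O)[C@]1(C)C(=O)C(C)=CC[C@@H]1C(C)=C | intermediate
8 | keto diol (1R,2S,5S,14R) | C=C[C@@](C)(O)CC[C@H](O)[C@]1(C)C(=O)C(C)=CC[C@@H]1C(C)=C | intermediate
9 | C2 isovalerate (1R,2S,5S,14R) | C=C[C@@](C)(O)CC[C@H](OC(=O)CC(C)C)[C@]1(C)C(=O)C(C)=CC[C@@H]1C(C)=C | intermediate
10 | 2-(trimethylsilyl)ethanol | C[Si](C)(C)CCO | starting material
11 | propanoyl chloride | CCC(=O)Cl | starting material
12 | 2-(trimethylsilyl)ethyl propanoate | CCC(=O)OCC[Si](C)(C)C | intermediate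
13 | acrolein | C=CC=O | starting material
14 | lithium enolate of 12 | CC=C([O-])OCC[Si](C)(C)C.[Li+] | intermediate
15 | 2-(trimethylsilyl)ethyl 3-hydroxy-2-methylpent-4-enoate | C=CC(O)C(C)C(=O)OCC[Si](C)(C)C | intermediate
16 | 2-(trimethylsilyl)ethyl 2-methyl-3-oxopent-4-enoate | C=CC(=O)C(C)C(=O)OCC[Si](C)(C)C | intermediate
17 | (6E)-enone β-keto ester (1R,2S,5S,14R; C17 epimers) | C[Si](C)(C)CCOC(=O)C(C)C(=O)/C=C/[C@@](C)(O)CC[C@H](OC(=O)CC(C)C)[C@]1(C)C(=O)C(C)=CC[C@@H]1C(C)=C | intermediate
18 | (E)-enol tosylate, (6E)-diene (1R,2S,5S,14R) | C[Si](C)(C)CCOC(=O)/C(C)=C(OS(=O)(=O)c1ccc(C)cc1)\C=C\[C@@](C)(O)CC[C@H](OC(=O)CC(C)C)[C@]1(C)C(=O)C(C)=CC[C@@H]1C(C)=C | intermediate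
19 | α-methoxy hydroperoxide at the former isopropenyl carbon (epimers there) | C[Si](C)(C)CCOC(=O)/C(C)=C(OS(=O)(=O)c1ccc(C)cc1)\C=C\[C@@](C)(O)CC[C@H](OC(=O)CC(C)C)[C@]1(C)C(=O)C(C)=CC[C@@H]1C(C)(OC)OO | intermediate
20 | peroxyacetate of 19 | C[Si](C)(C)CCOC(=O)/C(C)=C(OS(=O)(=O)c1ccc(C)cc1)\C=C\[C@@](C)(O)CC[C@H](OC(=O)CC(C)C)[C@]1(C)C(=O)C(C)=CC[C@@H]1C(C)(OC)OOC(C)=O | intermediate
21 | C14 acetate, C10 ketone (1S,2S,5S,14S) | C[Si](C)(C)CCOC(=O)/C(C)=C(OS(=O)(=O)c1ccc(C)cc1)\C=C\[C@@](C)(O)CC[C@H](OC(=O)CC(C)C)[C@]1(C)C(=O)C(C)=CC[C@@H]1OC(C)=O | intermediate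
22 | C10 exocyclic methylene diene (1S,2S,5S,14S) | C[Si](C)(C)CCOC(=O)/C(C)=C(OS(=O)(=O)c1ccc(C)cc1)\C=C\[C@@](C)(O)CC[C@H](OC(=O)CC(C)C)[C@]1(C)C(=C)C(C)=CC[C@@H]1OC(C)=O | intermediate
23 | C9 B-alkyl-9-BBN, C5 O-borinate (10S set) | C[Si](C)(C)CCOC(=O)/C(C)=C(OS(=O)(=O)c1ccc(C)cc1)\C=C\[C@@](C)(OB2C3CCCC2CCC3)CC[C@H](OC(=O)CC(C)C)[C@]1(C)[C@@H](CB2C3CCCC2CCC3)C(C)=CC[C@@H]1OC(C)=O | intermediate
24 | macrocyclic (6E,8(17)Z)-dienoate, silylethyl ester (1S,2S,5S,10S,14S) | CC(=O)O[C@H]1CC=C(C)[C@@H]2C/C(=C(\C)C(=O)OCC[Si](C)(C)C)/C=C/[C@@](C)(O)CC[C@H](OC(=O)CC(C)C)[C@@]12C | intermediate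
25 | macrocyclic (6E,8(17)Z)-dienoic acid (1S,2S,5S,10S,14S) | CC(=O)O[C@H]1CC=C(C)[C@@H]2C/C(=C(\C)C(=O)O)/C=C/[C@@](C)(O)CC[C@H](OC(=O)CC(C)C)[C@@]12C | intermediate
26 | 6-iodo butenolide, anti adduct (6R,7R drawn; the 6S,7S anti adduct gives the same olefin) | CC(=O)O[C@H]1CC=C(C)[C@@H]2CC3=C(C)C(=O)O[C@H]3[C@@H](I)[C@@](C)(O)CC[C@H](OC(=O)CC(C)C)[C@@]12C | intermediate
27 | CNP0208239.1 (1S,2S,5S,6E,10S,14S) | CC(=O)O[C@H]1CC=C(C)[C@@H]2CC3=C(C)C(=O)O/C3=C/[C@@](C)(O)CC[C@H](OC(=O)CC(C)C)[C@@]12C | target

## Count and risks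
Total step count: 15. Longest linear sequence: 12 (steps 1–5 and 9–15).

**Step 15, the new lactonisation.** The risks are attack of iodonium on the C11=C12 olefin, 6-endo closure, and slow catalyst turnover. The fallback uses known chemistry. It sets out from acid 25 and comes back at target 27. Treat 25 with I2 and NaHCO3 in MeCN/H2O at 0 °C and isolate iodolactone 26. Then remove HI in a separate operation with DBU in toluene. This is the classical halolactonisation–dehydrohalogenation route to alkylidene butenolides, and it has the same anti/anti stereochemical course.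

**Step 13, hydroboration and ring B closure.** The risks are oligomerisation, hydrolysis of the vinylogous tosylate, and an insufficient facial bias at C10. The fallback sets out from diene 22 and comes back at macrocycle 24 without any boron. It is an intramolecular reductive Heck-type 1,2-hydrovinylation with Pd2(dba)3, a phosphine and HCO2Na in DMA at high dilution. Zerovalent palladium inserts into the C8–OTs bond. The alkenylpalladium, tethered through the α-face C2 side chain, adds to the terminal diene carbon C9. Formate then delivers hydride from the palladium-bearing α face to the more substituted allyl terminus C10, which leaves the C11=C12 olefin in place.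

**Step 2, acylation by a lactone.** The risks are reversibility of the addition and hemiketal or enol ether side products. The fallback sets out from lactone 3 and comes back at β-diketone 6. Open 3 with MeNH(OMe)·HCl and iPrMgCl in THF to give the Weinreb amide (4S)-4-hydroxy-N-methoxy-N,4-dimethylhex-5-enamide F1. Then acylate dienolate 5 (3 equiv) with F1. The chelated tetrahedral adduct collapses only on quench and gives 6.

## Further compounds
F1 | step 2 | (4S)-4-hydroxy-N-methoxy-N,4-dimethylhex-5-enamide | C=C[C@@](C)(O)CCC(=O)N(C)OC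
F0 | step 13 | none | none
F0 | step 15 | none | none
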